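**Plan**

- Locants: ring B is the central benzene ring. C2/C3 are the inner dihydrofuran carbons (C2 carries the 4-hydroxyphenyl group). C8 is the Ar–CH carbon of the seven-membered ring and ring D is the resorcinol ring fused into it. C2'/C3' are the outer dihydrofuran carbons (C3' carries the 3,5-dihydroxyphenyl group).
- Cuts: the eight phenols go back to methyl ethers. The C2'–C3' bond goes back to a diaryl carbene at C3' and the O–CH2 group of a 4-methoxybenzyl ether on the neighbouring ring B oxygen. The C3'–ring B bond goes back to an aryl bromide and 3,5-dimethoxybenzonitrile. The C8–ring D bond goes back to a stilbene (aldehyde plus phosphonate). The C2–C3 bond goes back to a first carbene insertion on a symmetric ring B dibromide.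
- Feature used: C3' is a diaryl methine on ring B next to the ring oxygen and C2' is an O–CH(aryl) carbon. C2'–C3' is therefore the bond a diaryl carbene forms with a benzylic ether C–H bond five atoms away, and both centres lie far from C2, C3 and C8.
- Forward order: ring B is functionalised, then come the inner dihydrofuran (step 5), the stilbene (step 9), the seven-membered ring (step 10), the outer dihydrofuran (step 13) and the free phenols (step 14).
- Stereochemistry: C3 comes from Rh2(S-PTAD)4 and C3' from Rh2(R-PTAD)4 (catalyst control). C2 and C2' become trans by acid equilibration of the O-benzylic carbons. C8 comes from substrate control in the Friedel–Crafts closure.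

Key step: step 13

Remark 1 (assumption): the sense of induction is taken as Rh2(S-PTAD)4 (Rh2[(S)-1-adamantyl(phthalimido)acetate]4) giving 3S in step 5 and Rh2(R-PTAD)4 giving 3'R in step 13; if it is the opposite, the two catalyst enantiomers are exchanged between these steps.

Remark 2 (assumption): both insertions are taken to give the 2,3-cis dihydrofuran first, as is usual for this reaction class, so each O-benzylic carbon is equilibrated to trans by acid afterwards.

**Route**

Step 1
Reactants: 1 3,5-dihydroxybenzyl alcohol; 2 4-methoxybenzyl chloride (2.2 equiv in total)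
Product: 3 [3,5-bis(4-methoxybenzyloxy)phenyl]methanol
Conditions: 2 (2.2 equiv), K2CO3 (3 equiv), n-Bu4NI (cat.), DMF, 60 °C
Reagents that add atoms: 4-methoxybenzyl chloride (second equivalent of 2), COc1ccc(CCl)cc1
Why: Twofold Williamson etherification consumes one molecule of 2 at each phenol under carbonate base and leaves the much less acidic benzylic alcohol untouched, as in the standard preparation of 3,5-bis(benzyloxy)benzyl alcohol.

Step 2
Reactants: 3 [3,5-bis(4-methoxybenzyloxy)phenyl]methanol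
Product: 4 [2,6-dibromo-3,5-bis(4-methoxybenzyloxy)phenyl]methanol
Conditions: NBS (2.05 equiv), MeCN, 0 °C → rt, dark
Reagents that add atoms: N-bromosuccinimide, BrN1C(=O)CCC1=O
Why: Electrophilic aromatic bromination should go twice to the positions that are ortho to one ether oxygen and para to the other (C2 and C6), as in the 4,6-dibromination of resorcinol diethers, and not to the crowded C4 between the two ethers or to the less activated anisyl rings.

Step 3
Reactants: 4 [2,6-dibromo-3,5-bis(4-methoxybenzyloxy)phenyl]methanol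
Product: 5 [2,6-dibromo-3,5-bis(4-methoxybenzyloxy)benzyloxy]triisopropylsilane
Conditions: TIPSOTf, 2,6-lutidine, CH2Cl2, 0 °C
Reagents that add atoms: triisopropylsilyl trifluoromethanesulfonate, CC(C)[Si](OS(=O)(=O)C(F)(F)F)(C(C)C)C(C)C
Why: Silylation of the primary alcohol, with the bulky triisopropylsilyl group chosen because it resists oxygen-to-carbon silyl migration to the ortho-lithiated carbon in step 4 (retro-Brook rearrangement) and shields the ether oxygen from the carbene in step 5.

Step 4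
Reactants: 5 [2,6-dibromo-3,5-bis(4-methoxybenzyloxy)benzyloxy]triisopropylsilane; 6 3,5-dimethoxybenzonitrile
Product: 9 [3-bromo-4,6-bis(4-methoxybenzyloxy)-2-(triisopropylsilyloxymethyl)phenyl](3,5-dimethoxyphenyl)methanone hydrazone (E/Z mixture), via aryllithium 7 (not isolated), via N–H ketimine 8 (not isolated)
Conditions: n-BuLi (1.05 equiv), THF, −78 °C; 6, −78 → 0 °C; AcOH; then N2H4·H2O, EtOH, 60 °C
Reagents that add atoms: hydrazine (as the hydrate), NN
Why: Bromine–lithium exchange on the symmetric dibromide should stop after one exchange because the aryllithium resists a second one, addition to the nitrile gives the N–H ketimine, and transimination with hydrazine (loss of ammonia) gives the hydrazone of a di-ortho-substituted benzophenone that would condense only sluggishly from the ketone.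

Step 5
Reactants: 9 the hydrazone from step 4
Product: 11 (2R,3S)-5-bromo-3-(3,5-dimethoxyphenyl)-6-(4-methoxybenzyloxy)-2-(4-methoxyphenyl)-4-(triisopropylsilyloxymethyl)-2,3-dihydrobenzofuran (2,3-cis), via diaryldiazomethane 10 (not isolated)
Conditions: MnO2, CH2Cl2, 0 °C; filter; Rh2(S-PTAD)4 (1 mol %), CH2Cl2, 0 °C
Reagents that add atoms: none
Why: Oxidation of the hydrazone gives the diaryldiazomethane, Rh2(S-PTAD)4 expels N2 to give a donor/donor carbene that inserts into the adjacent O–CH2–anisyl C–H bond (intramolecular 1,5 C–H insertion) and closes the inner dihydrofuran, the chiral carboxylate ligands setting C3 as S, while the kinetic cis arrangement at C2 is carried on because C2 is equilibrated in step 10.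

Step 6
Reactants: 11 the cis dihydrobenzofuran silyl ether
Product: 12 [(2R,3S)-5-bromo-3-(3,5-dimethoxyphenyl)-6-(4-methoxybenzyloxy)-2-(4-methoxyphenyl)-2,3-dihydrobenzofuran-4-yl]methanol
Conditions: TBAF, THF, 0 °C → rt
Reagents that add atoms: none
Why: Fluoride-induced desilylation cleaves only the Si–O bond and leaves the aryl bromide, the ethers and both stereocentres untouched.

Step 7
Reactants: 12 the benzylic alcohol
Product: 13 (2R,3S)-5-bromo-3-(3,5-dimethoxyphenyl)-6-(4-methoxybenzyloxy)-2-(4-methoxyphenyl)-2,3-dihydrobenzofuran-4-carbaldehyde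
Conditions: IBX, EtOAc, 75 °C
Reagents that add atoms: none
Why: IBX oxidises the benzylic alcohol to the aldehyde under neutral conditions, which avoids acid-induced attack of the aldehyde on the nearby dimethoxyphenyl ring.

Step 8
Reactants: 14 2,4-dimethoxybenzyl alcohol
Product: 15 diethyl (2,4-dimethoxybenzyl)phosphonate
Conditions: P(OEt)3, ZnI2, THF, reflux
Reagents that add atoms: triethyl phosphite, CCOP(OCC)OCC
Why: The ZnI2-mediated Arbuzov-type conversion of an electron-rich benzylic alcohol into its phosphonate avoids the unstable 2,4-dimethoxybenzyl halide.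

Step 9
Reactants: 13 the aldehyde; 15 diethyl (2,4-dimethoxybenzyl)phosphonate
Product: 16 (2R,3S)-5-bromo-4-[(E)-2-(2,4-dimethoxyphenyl)ethenyl]-3-(3,5-dimethoxyphenyl)-6-(4-methoxybenzyloxy)-2-(4-methoxyphenyl)-2,3-dihydrobenzofuran
Conditions: KOt-Bu, THF, 0 °C → rt
Reagents that add atoms: none
Why: Horner–Wadsworth–Emmons olefination with the benzylic phosphonate anion should give the E-stilbene, and the alkene geometry is not critical because either isomer gives the same cation in step 10.

Step 10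
Reactants: 16 the stilbene
Product: 19 (2S,3S,8S)-tetracyclic bromophenol (5-bromo-6-hydroxy-2,3-trans-dihydrobenzofuran whose C4 is bridged by CH2–C8H(2,4-dimethoxyphenyl) to the ortho carbon of ring D), via cyclised cis PMB ether 17 (not isolated), via cis bromophenol 18 (not isolated)
Conditions: CF3CO2H, PhSMe, CH2Cl2, 0 °C → rt
Reagents that add atoms: none
Why: Protonation of the stilbene at the carbon next to ring B gives the 2,4-dimethoxybenzylic cation, which ring D captures ortho to a methoxy group (intramolecular Friedel–Crafts alkylation, the same closure that converts ε-viniferin into ampelopsin B) with the aryl group pseudo-axial and away from the flanking ring D methoxy group so that C8 should be S, while the same acid cleaves the 4-methoxybenzyl aryl ether (thioanisole takes up the benzyl cation) and reversibly ionises the O–C2 bond so that C2 settles as the trans (2S) isomer.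

Step 11
Reactants: 19 the tetracyclic bromophenol; 2 4-methoxybenzyl chloride
Product: 20 (2S,3S,8S)-tetracyclic bromide carrying the 6-(4-methoxybenzyloxy) group
Conditions: K2CO3, n-Bu4NI (cat.), DMF, 50 °C
Reagents that add atoms: none
Why: Williamson etherification of the single free phenol restores the benzylic ether whose C–H bond is needed in step 13.

Step 12
Reactants: 20 the tetracyclic bromide; 6 3,5-dimethoxybenzonitrile
Product: 23 (2S,3S,8S)-tetracyclic hydrazone with C(=N–NH2)(3,5-dimethoxyphenyl) at C5 next to the 6-(4-methoxybenzyloxy) group (E/Z mixture), via aryllithium 21 (not isolated), via N–H ketimine 22 (not isolated)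
Conditions: n-BuLi (1.1 equiv), THF, −78 °C; 6, −78 → 0 °C; AcOH; then N2H4·H2O, EtOH, 60 °C
Reagents that add atoms: hydrazine (as the hydrate), NN
Why: As in step 4, bromine–lithium exchange at −78 °C is faster than deprotonation of any benzylic position, the aryllithium adds to the nitrile, and transimination of the resulting N–H ketimine with hydrazine gives a hydrazone at a ring carbon flanked by the benzyloxy group and the ring methylene.

Step 13
Reactants: 23 the tetracyclic hydrazone
Product: 26 (2S,3S,8S,2'R,3'R)-octamethyl ether of the target (both dihydrofurans trans), via diaryldiazomethane 24 (not isolated), via 2',3'-cis octamethyl ether 25 (not isolated)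
Conditions: MnO2, CH2Cl2, 0 °C; filter; Rh2(R-PTAD)4 (2 mol %), CH2Cl2, 0 °C → rt; then CF3CO2H, rt
Reagents that add atoms: none
Why: MnO2 dehydrogenates the hydrazone to the diaryldiazomethane 24, Rh2(R-PTAD)4 expels N2 to give a donor/donor carbene at C3', and this carbene inserts into a C–H bond of the neighbouring O–CH2–anisyl group in a concerted, hydride-transfer-like step. The closest known reaction type is the enantioselective intramolecular C–H insertion of diaryl carbenes, generated from hydrazones by in situ oxidation, into benzylic ether C–H bonds to give 2,3-diaryl-2,3-dihydrobenzofurans. The outer dihydrofuran closes by 1,5-insertion, the carbene carbon bonding to the ether carbon through a five-membered cyclic transition state to form C2'–C3'. C3' is set by the chiral carboxylate ligands of Rh2(R-PTAD)4, which decide the face of the carbene that meets the C–H bond and should override the three remote centres, whereas C2' forms cis under kinetic control and is then equilibrated to trans (2'R) by CF3CO2H through reversible ionisation of the O–C2' bond to the anisyl-stabilised cation. The step needs site selectivity for the ether C–H bond over the diarylmethine C8–H bond (also a 1,5 relationship) and over azine formation; the ether oxygen and the anisyl ring make the O–CH2 hydrogens the best hydride donors, the C8–H bond is tertiary and points away, and the carbene has no β-hydrogen to divert it.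

Step 14
Reactants: 26 the octamethyl ether
Product: 27 CNP0154047.3, the (2S,3S,8S,2'R,3'R)-octaphenol
Conditions: BBr3 (excess), CH2Cl2, −78 °C → rt; then MeOH, H2O
Reagents that add atoms: none
Why: BBr3 cleaves the eight aryl methyl ethers through aryloxy-dibromoboranes (Lewis acid O-demethylation), and any reversible opening of the O-benzylic bonds should return to the trans dihydrofurans, which are the thermodynamic isomers.

**Compound list**

1 | 3,5-dihydroxybenzyl alcohol | OCc1cc(O)cc(O)c1 | starting material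
2 | 4-methoxybenzyl chloride | COc1ccc(CCl)cc1 | starting material
3 | [3,5-bis(4-methoxybenzyloxy)phenyl]methanol | OCc1cc(OCc2ccc(OC)cc2)cc(OCc2ccc(OC)cc2)c1 | intermediate
4 | [2,6-dibromo-3,5-bis(4-methoxybenzyloxy)phenyl]methanol | OCc1c(Br)c(OCc2ccc(OC)cc2)cc(OCc2ccc(OC)cc2)c1Br | intermediate
5 | [2,6-dibromo-3,5-bis(4-methoxybenzyloxy)benzyloxy]triisopropylsilane | CC(C)[Si](OCc1c(Br)c(OCc2ccc(OC)cc2)cc(OCc2ccc(OC)cc2)c1Br)(C(C)C)C(C)C | intermediate
6 | 3,5-dimethoxybenzonitrile | COc1cc(OC)cc(C#N)c1 | starting material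
7 | 3-bromo-4,6-bis(4-methoxybenzyloxy)-2-(triisopropylsilyloxymethyl)phenyllithium (not isolated) | CC(C)[Si](OCc1c(Br)c(OCc2ccc(OC)cc2)cc(OCc2ccc(OC)cc2)c1[Li])(C(C)C)C(C)C | intermediate
8 | [3-bromo-4,6-bis(4-methoxybenzyloxy)-2-(triisopropylsilyloxymethyl)phenyl](3,5-dimethoxyphenyl)methanimine (not isolated) | CC(C)[Si](OCc1c(Br)c(OCc2ccc(OC)cc2)cc(OCc2ccc(OC)cc2)c1C(=N)c1cc(OC)cc(OC)c1)(C(C)C)C(C)C | intermediate
9 | hydrazone of [3-bromo-4,6-bis(4-methoxybenzyloxy)-2-(triisopropylsilyloxymethyl)phenyl](3,5-dimethoxyphenyl)methanone, E/Z mixture | CC(C)[Si](OCc1c(Br)c(OCc2ccc(OC)cc2)cc(OCc2ccc(OC)cc2)c1C(=NN)c1cc(OC)cc(OC)c1)(C(C)C)C(C)C | intermediate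
10 | [3-bromo-4,6-bis(4-methoxybenzyloxy)-2-(triisopropylsilyloxymethyl)phenyl](3,5-dimethoxyphenyl)diazomethane (not isolated) | CC(C)[Si](OCc1c(Br)c(OCc2ccc(OC)cc2)cc(OCc2ccc(OC)cc2)c1C(=[N+]=[N-])c1cc(OC)cc(OC)c1)(C(C)C)C(C)C | intermediate
11 | (2R,3S)-5-bromo-3-(3,5-dimethoxyphenyl)-6-(4-methoxybenzyloxy)-2-(4-methoxyphenyl)-4-(triisopropylsilyloxymethyl)-2,3-dihydrobenzofuran (cis) | COc1ccc([C@@H]2Oc3cc(OCc4ccc(OC)cc4)c(Br)c(CO[Si](C(C)C)(C(C)C)C(C)C)c3[C@@H]2c2cc(OC)cc(OC)c2)cc1 | intermediate
12 | [(2R,3S)-5-bromo-3-(3,5-dimethoxyphenyl)-6-(4-methoxybenzyloxy)-2-(4-methoxyphenyl)-2,3-dihydrobenzofuran-4-yl]methanol | COc1ccc([C@@H]2Oc3cc(OCc4ccc(OC)cc4)c(Br)c(CO)c3[C@@H]2c2cc(OC)cc(OC)c2)cc1 | intermediate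
13 | (2R,3S)-5-bromo-3-(3,5-dimethoxyphenyl)-6-(4-methoxybenzyloxy)-2-(4-methoxyphenyl)-2,3-dihydrobenzofuran-4-carbaldehyde | COc1ccc([C@@H]2Oc3cc(OCc4ccc(OC)cc4)c(Br)c(C=O)c3[C@@H]2c2cc(OC)cc(OC)c2)cc1 | intermediate
14 | 2,4-dimethoxybenzyl alcohol | COc1ccc(CO)c(OC)c1 | starting material
15 | diethyl (2,4-dimethoxybenzyl)phosphonate | CCOP(=O)(Cc1ccc(OC)cc1OC)OCC | intermediate
16 | (2R,3S)-5-bromo-4-[(E)-2-(2,4-dimethoxyphenyl)ethenyl]-3-(3,5-dimethoxyphenyl)-6-(4-methoxybenzyloxy)-2-(4-methoxyphenyl)-2,3-dihydrobenzofuran | COc1ccc([C@@H]2Oc3cc(OCc4ccc(OC)cc4)c(Br)c(/C=C/c4ccc(OC)cc4OC)c3[C@@H]2c2cc(OC)cc(OC)c2)cc1 | intermediate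
17 | (2R,3S,8S)-tetracycle after seven-membered ring closure: 2,3-cis, 5-bromo, 6-(4-methoxybenzyloxy), C8 bearing 2,4-dimethoxyphenyl (not isolated) | COc1ccc([C@@H]2Oc3cc(OCc4ccc(OC)cc4)c(Br)c4c3[C@@H]2c2cc(OC)cc(OC)c2[C@H](c2ccc(OC)cc2OC)C4)cc1 | intermediate
18 | (2R,3S,8S)-tetracyclic bromophenol, 2,3-cis, 6-OH (not isolated) | COc1ccc([C@@H]2Oc3cc(O)c(Br)c4c3[C@@H]2c2cc(OC)cc(OC)c2[C@H](c2ccc(OC)cc2OC)C4)cc1 | intermediate
19 | (2S,3S,8S)-tetracyclic bromophenol, 2,3-trans, 5-bromo, 6-OH | COc1ccc([C@H]2Oc3cc(O)c(Br)c4c3[C@@H]2c2cc(OC)cc(OC)c2[C@H](c2ccc(OC)cc2OC)C4)cc1 | intermediate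
20 | (2S,3S,8S)-tetracyclic bromide, 6-(4-methoxybenzyloxy) | COc1ccc([C@H]2Oc3cc(OCc4ccc(OC)cc4)c(Br)c4c3[C@@H]2c2cc(OC)cc(OC)c2[C@H](c2ccc(OC)cc2OC)C4)cc1 | intermediate
21 | (2S,3S,8S)-tetracyclic aryllithium, lithium at C5 (not isolated) | COc1ccc([C@H]2Oc3cc(OCc4ccc(OC)cc4)c([Li])c4c3[C@@H]2c2cc(OC)cc(OC)c2[C@H](c2ccc(OC)cc2OC)C4)cc1 | intermediate
22 | (2S,3S,8S)-tetracyclic N–H ketimine, C(=NH)(3,5-dimethoxyphenyl) at C5 (not isolated) | COc1ccc([C@H]2Oc3cc(OCc4ccc(OC)cc4)c(C(=N)c4cc(OC)cc(OC)c4)c4c3[C@@H]2c2cc(OC)cc(OC)c2[C@H](c2ccc(OC)cc2OC)C4)cc1 | intermediate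
23 | (2S,3S,8S)-tetracyclic hydrazone, C(=N–NH2)(3,5-dimethoxyphenyl) at C5, 6-(4-methoxybenzyloxy), E/Z mixture | COc1ccc([C@H]2Oc3cc(OCc4ccc(OC)cc4)c(C(=NN)c4cc(OC)cc(OC)c4)c4c3[C@@H]2c2cc(OC)cc(OC)c2[C@H](c2ccc(OC)cc2OC)C4)cc1 | intermediate
24 | (2S,3S,8S)-tetracyclic diaryldiazomethane (not isolated) | COc1ccc([C@H]2Oc3cc(OCc4ccc(OC)cc4)c(C(=[N+]=[N-])c4cc(OC)cc(OC)c4)c4c3[C@@H]2c2cc(OC)cc(OC)c2[C@H](c2ccc(OC)cc2OC)C4)cc1 | intermediate
25 | (2S,3S,8S,2'S,3'R)-octamethyl ether, outer dihydrofuran cis (not isolated) | COc1ccc([C@H]2Oc3cc4c(c5c3[C@@H]2c2cc(OC)cc(OC)c2[C@H](c2ccc(OC)cc2OC)C5)[C@@H](c2cc(OC)cc(OC)c2)[C@@H](c2ccc(OC)cc2)O4)cc1 | intermediate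
26 | (2S,3S,8S,2'R,3'R)-octamethyl ether of the target, both dihydrofurans trans | COc1ccc([C@H]2Oc3cc4c(c5c3[C@@H]2c2cc(OC)cc(OC)c2[C@H](c2ccc(OC)cc2OC)C5)[C@@H](c2cc(OC)cc(OC)c2)[C@H](c2ccc(OC)cc2)O4)cc1 | intermediate
27 | CNP0154047.3, (2S,3S,8S,2'R,3'R)-octaphenol | Oc1ccc([C@H]2Oc3cc4c(c5c3[C@@H]2c2cc(O)cc(O)c2[C@H](c2ccc(O)cc2O)C5)[C@@H](c2cc(O)cc(O)c2)[C@H](c2ccc(O)cc2)O4)cc1 | target

**Step count and risks**

Total steps: 14. Longest linear sequence: 13 (steps 1–7 and 9–14; step 8 is a one-step branch).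

Steps most likely to fail:

1. Step 13 (key step). The carbene carbon sits between the benzyloxy group and the ring methylene, so N2 loss on the bulky Rh2(R-PTAD)4 may be slow and the diazo compound may drift to azine. Insertion into the C8–H bond may compete, a mismatched catalyst–substrate pairing may lower the selectivity at C3', and the acid equilibration may erode C3' through elimination and re-protonation. Fallback: the route leaves from bromide 20. Bromine–lithium exchange (n-BuLi, −78 °C) and acylation with N-methoxy-N-methyl-3,5-dimethoxybenzamide should give the diaryl ketone F1. The phosphazene base P4-t-Bu then deprotonates the O–CH2–anisyl group, and aldol-type closure onto the ketone gives the tertiary alcohol F2, which loses water (TsOH if needed) to the 2,3-diarylbenzofuran F3. Ionic hydrogenation (Et3SiH, CF3CO2H) of F3 should give the trans-2,3-dihydrobenzofuran and rejoins the route at 26. In this fallback the face at C3' is set by the existing stereocentres, so a separation of diastereomers may be needed.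

2. Step 12. The aryllithium next to the O–CH2–aryl group may abstract a benzylic proton (anion translocation followed by Wittig rearrangement) or add slowly to the nitrile, and a slow transimination may let the ketimine hydrolyse to the ketone. Fallback: the route leaves from bromophenol 19. Esterification with 3,5-dimethoxybenzoyl chloride (Et3N, DMAP) gives the aryl ester F4. Bromine–lithium exchange with s-BuLi at −95 °C triggers oxygen-to-carbon acyl migration (anionic Fries rearrangement) to the ortho-hydroxy ketone F5. Alkylation with 2 and K2CO3 gives the diaryl ketone F1 already named above. Condensation with 1,2-bis(tert-butyldimethylsilyl)hydrazine and Sc(OTf)3 (cat.) gives the N-silyl hydrazone F6, and TBAF releases the hydrazone, so the route is rejoined at 23.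

3. Step 10. The 4-methoxybenzyl cation is set free while the stilbene cation is cyclising, so incomplete scavenging may lead to benzylation of the dimethoxyphenyl rings, a scavenger strong enough to prevent this may intercept the stilbene cation, and closure may occur from the wrong face at C8. Fallback: the route leaves from 11 and separates the three acid events. CF3CO2H with a large excess of 1,3,5-trimethoxybenzene removes the benzyl ether and equilibrates C2, giving the trans phenol F7. MOMCl and i-Pr2NEt give the methoxymethyl ether F8. TBAF gives the alcohol F9, IBX the aldehyde F10, and olefination with 15 and KOt-Bu the stilbene F11. TsOH in MeOH/CH2Cl2 then closes the seven-membered ring with loss of the methoxymethyl group and rejoins the route at 19.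

**Further compounds**

F1 | step 13 | (2S,3S,8S)-tetracyclic diaryl ketone, C(=O)(3,5-dimethoxyphenyl) at C5, 6-(4-methoxybenzyloxy) | COc1ccc([C@H]2Oc3cc(OCc4ccc(OC)cc4)c(C(=O)c4cc(OC)cc(OC)c4)c4c3[C@@H]2c2cc(OC)cc(OC)c2[C@H](c2ccc(OC)cc2OC)C4)cc1
F2 | step 13 | (2S,3S,8S)-pentacyclic tertiary alcohol, 3'-hydroxy-2'-(4-methoxyphenyl)-3'-(3,5-dimethoxyphenyl) outer dihydrofuran, mixture at C2' and C3' | COc1ccc([C@H]2Oc3cc4OC(c5ccc(OC)cc5)C(O)(c5cc(OC)cc(OC)c5)c4c4c3[C@@H]2c2cc(OC)cc(OC)c2[C@H](c2ccc(OC)cc2OC)C4)cc1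
F3 | step 13 | (2S,3S,8S)-benzofuran, outer ring aromatic with 2'-(4-methoxyphenyl) and 3'-(3,5-dimethoxyphenyl) | COc1ccc([C@H]2Oc3cc4oc(-c5ccc(OC)cc5)c(-c5cc(OC)cc(OC)c5)c4c4c3[C@@H]2c2cc(OC)cc(OC)c2[C@H](c2ccc(OC)cc2OC)C4)cc1
F4 | step 12 | (2S,3S,8S)-tetracyclic bromide, 6-O-(3,5-dimethoxybenzoyl) ester | COc1ccc([C@H]2Oc3cc(OC(=O)c4cc(OC)cc(OC)c4)c(Br)c4c3[C@@H]2c2cc(OC)cc(OC)c2[C@H](c2ccc(OC)cc2OC)C4)cc1
F5 | step 12 | (2S,3S,8S)-tetracyclic ortho-hydroxy ketone, 6-OH, C(=O)(3,5-dimethoxyphenyl) at C5 | COc1ccc([C@H]2Oc3cc(O)c(C(=O)c4cc(OC)cc(OC)c4)c4c3[C@@H]2c2cc(OC)cc(OC)c2[C@H](c2ccc(OC)cc2OC)C4)cc1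
F6 | step 12 | N-tert-butyldimethylsilyl hydrazone of ketone F1 | COc1ccc([C@H]2Oc3cc(OCc4ccc(OC)cc4)c(C(=NN[Si](C)(C)C(C)(C)C)c4cc(OC)cc(OC)c4)c4c3[C@@H]2c2cc(OC)cc(OC)c2[C@H](c2ccc(OC)cc2OC)C4)cc1
F7 | step 10 | (2S,3S)-5-bromo-3-(3,5-dimethoxyphenyl)-2-(4-methoxyphenyl)-4-(triisopropylsilyloxymethyl)-2,3-dihydrobenzofuran-6-ol (trans) | COc1ccc([C@H]2Oc3cc(O)c(Br)c(CO[Si](C(C)C)(C(C)C)C(C)C)c3[C@@H]2c2cc(OC)cc(OC)c2)cc1
F8 | step 10 | 6-O-methoxymethyl ether of F7 | COc1ccc([C@H]2Oc3cc(OCOC)c(Br)c(CO[Si](C(C)C)(C(C)C)C(C)C)c3[C@@H]2c2cc(OC)cc(OC)c2)cc1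
F9 | step 10 | [(2S,3S)-5-bromo-3-(3,5-dimethoxyphenyl)-6-(methoxymethoxy)-2-(4-methoxyphenyl)-2,3-dihydrobenzofuran-4-yl]methanol | COc1ccc([C@H]2Oc3cc(OCOC)c(Br)c(CO)c3[C@@H]2c2cc(OC)cc(OC)c2)cc1
F10 | step 10 | (2S,3S)-5-bromo-3-(3,5-dimethoxyphenyl)-6-(methoxymethoxy)-2-(4-methoxyphenyl)-2,3-dihydrobenzofuran-4-carbaldehyde | COc1ccc([C@H]2Oc3cc(OCOC)c(Br)c(C=O)c3[C@@H]2c2cc(OC)cc(OC)c2)cc1
F11 | step 10 | (2S,3S)-5-bromo-4-[(E)-2-(2,4-dimethoxyphenyl)ethenyl]-3-(3,5-dimethoxyphenyl)-6-(methoxymethoxy)-2-(4-methoxyphenyl)-2,3-dihydrobenzofuran | COc1ccc([C@H]2Oc3cc(OCOC)c(Br)c(/C=C/c4ccc(OC)cc4OC)c3[C@@H]2c2cc(OC)cc(OC)c2)cc1
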